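Compound numbers used below are those of the steps and of the compound list.

## Analysis of the target

Target 19 is a dihydrochalcone built on a 2,5-dihydro-1-benzoxepine: ring A, a phloroglucinol-type benzene, is fused through C5a and C9a to the seven-membered ring C (O1, C2H2, C3 bearing the methyl group, C4H, C5H2). Ring A carries hydroxyls at C6 and C8, the ether oxygen O1 on C9a, one hydrogen at C9 and, at C7 between the two hydroxyls, a 3-(3,4-dihydroxyphenyl)propanoyl chain ending in the catechol ring B. There is no stereocentre; the only geometric element, the C3=C4 double bond, is held cis by ring C, so every selectivity question is one of constitution. Two of them decide the synthesis: the double bond must stay at C3=C4, out of conjugation with ring A (C4=C5) and with O1 (C2=C3), and the acyl chain must go to C7 and not to C9. Sensitive are the very electron-rich ring A and the catechol (oxidants, electrophiles), the C5 methylene, which is benzylic and allylic at once, the allylic aryl ether C2–O1, and the trisubstituted alkene, which limits the use of strong acid. The difficulty is to close a seven-membered ring on a symmetric phloroglucinol whose three oxygens must be told apart, with the alkene fixed in the skipped position. The strategy rests on C5: it is a CH2 on C5a, ortho to the oxygens on C6 and C9a and para to the one on C8, so a positive charge there is exceptionally well stabilised, and its neighbour C4 is an alkene carbon that a silicon substituent can mark as the point of attack.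

## Retrosynthetic reasoning

19 from 18. No skeletal bond is cut; the four phenols are unmasked last from the tetra-acetal 18. They have to stay protected until then because the preceding step uses an aryllithium. The forward step must remove four acetals without protonating the C3=C4 bond.

18 from 13 and 16. The bond between C7 and the ketone carbon is cut, which divides the molecule into two halves of similar size. C7 is chosen because in 13 it is the only ring carbon lying between two acetal oxygens, so it can be turned into the carbanion 17 without a halogen handle; an electrophilic acylation would not distinguish C7 from C9 and would need a Lewis acid that the alkene does not tolerate. The forward reaction has to metalate C7 rather than C9, C5 or C2 and stop at the ketone, which the N-methoxy-N-methyl amide 16 ensures.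

13 from 12 from 11. Here only the oxygen substituents at C6 and C8 change. Silyl ethers are wanted for the ring closure (they do not take part in cation chemistry), acetal ethers for the metalation (they direct it), so the exchange through diol 12 is the price of using each group where it works.

11 from 10. The C4–C5 bond is cut. Cutting C2–O1 or C3=C4 instead would leave a carbon chain on C5a that could only come from C-alkylation of a phloroglucinol. With the C4–C5 cut, C5 becomes a one-carbon substituent at the alcohol oxidation level and the rest of ring C hangs on an oxygen. The forward reaction must ionise the benzylic alcohol of 10, close a seven-membered ring in preference to intermolecular arylation, and leave the double bond at C3=C4 only; a trimethylsilyl group on C4 is there for that purpose.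

10 from 9 from 8 and 6, and 8 from 7. The alcohol comes from the aldehyde 9 by hydride reduction. The O1–C2 bond is then cut, giving phenol 8 and allylic alcohol 6; etherification under neutral redox-condensation conditions spares the aryl silyl ethers. In 8 the symmetry of 7 is broken by the aldehyde, which holds one ortho hydroxyl in a hydrogen bond and lets the other two be silylated. The aldehyde carbon of 7 becomes C5.

6 from 4 from 3 from 1. The C–Si bond is traced back to a C–I bond of the same geometry. In 3 the iodine is cis to the CH2OH group because it replaces a metal that was held there by chelation during carbometalation of 1, which also brings in the methyl group. The silyl group is delivered from oxygen to carbon inside the cis-configured vinyllithium 5, so the Z geometry of 6 follows from that of 3.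

16 from 15 from 14. The amide bond and the two catechol acetals are cut; 14 is commercial. The catechol gets the same protecting group as ring A so that one final step removes all four.

## Alternatives that were turned down

Alternative 1: The cut is made inside ring A, between the acyl-bearing carbon C7 and one of its hydroxyl-bearing neighbours, and the ring is unfolded into a polyketide chain stored as the pyrone A1 (6-{4-[3,4-bis(methoxymethoxy)phenyl]-2-oxobutyl}-4-hydroxy-2H-pyran-2-one). In the forward key step a magnesium alkoxide opens the lactone of A1; in the chelated open-chain form the methylene between the two ketones nearest the aryl end attacks the ester carbonyl in a Claisen condensation, and enolisation gives the acylphloroglucinol A2.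
- For it: the acyl chain sits between two hydroxyls by construction, so no site selectivity of acylation is needed. On this point it is stronger than the chosen route, which depends on the selective metalation of 13. Chelation by magnesium also steers the chain towards Claisen and away from aldol closure.
- Against it: the step builds the one ring that can be bought, and forms no part of ring C. After A2 the oxepine would still have to be annulated onto a symmetric triphenol with two equivalent ring CH positions, by C-alkylation next to a selectively O-alkylated para hydroxyl, on a ring now deactivated by the ketone. A1 itself needs several polyanion acylation steps.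
- Comparison: the chosen strategy spends its key step on the seven-membered ring and the alkene position, the actual problem, and pays with a late metalation.

Alternative 2: The C2–C3 bond is cut. The precursor A3 (3-[3,4-bis(methoxymethoxy)phenyl]-1-{2,6-dihydroxy-4-[(phenylsulfanyl)methoxy]-3-[(Z)-3-(trimethylsilyl)but-2-enyl]phenyl}propan-1-one) carries an O,S-acetal on the oxygen that becomes O1 and a vinylsilane chain on C5a. A thiophilic sulfonium activator removes the phenylthio group, and the aryloxymethyl cation is attacked by the silicon-bearing alkene carbon, closing the oxepine to A4, the target with ring B still protected.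
- For it: an oxygen-stabilised CH2 cation is the classical initiator for this kind of terminator, so the precedent for the ring closure is closer than for the chosen step. The acyl chain is already in place, the ketone tempers the nucleophilicity of ring A, and only one deprotection follows. On precedent and convergence it is as strong or stronger.
- Against it: the new bond must form at C3, a fully substituted carbon bearing both methyl and silicon. Alkyl substitution favours charge at C3 and silicon favours charge at C4, whereas in 10 both controls point the same way and the bond forms at a CH. The activator is a sulfur electrophile that can also attack the vinylsilane or the free-phenol ring. A3 requires C-alkylation of an acylphloroglucinol with a stereodefined chain whose silicon and methyl share one carbon, then selective O-alkylation of one of three phenols.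
- Comparison: the chosen strategy offers a precursor reached from a symmetric aldehyde by O-functionalisation only, and matched regiocontrol in the terminator.

Alternative 3: Ring C is traced back to a spiro-fused vinylcyclopropane, A5 (6-(tert-butyldimethylsilyloxy)-1-(prop-1-en-2-yl)spiro[2.5]octane-4,8-dione). On neutral heating a retro-Claisen shift joins a ring carbonyl oxygen to the isopropenyl CH2 (O1–C2) while the cyclopropane bond between the spiro carbon and the substituted carbon (C5a–C4) breaks, giving the racemic enone A6 (8-(tert-butyldimethylsilyloxy)-3-methyl-2,5,8,9-tetrahydro-1-benzoxepin-6(7H)-one).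
- For it: the reaction is pericyclic and needs no acid, so the alkene position follows from the topology. No electron-rich arene is present yet, so intermolecular arylation cannot occur. One carbonyl is always cis to the alkenyl group in a spiro dione. On cleanliness of the ring-forming event it is as strong or stronger.
- Against it: ring A arrives at the wrong oxidation level. A6 must be desilylated, oxidised at C8 and tautomerised before it reaches diol 12, and a stereocentre is carried and then destroyed. A5 needs a double alkylation of a protected 5-hydroxy cyclic 1,3-dione with an unsymmetrical 2-methylbutene-1,4-diyl bis-electrophile, which can also give the methyl vinyl cyclopropane isomer. Acyl vinylcyclopropanes can also open to five-membered enol ethers. The alternative joins the chosen route at 12, so it solves nothing of the endgame.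
- Comparison: the chosen strategy works at the aromatic oxidation level from the first step, with no redox adjustment, and reaches 12 in no more steps.

Key step: step 7

Remark: metal alkoxides and the tetrahedral amide adduct that are only protonated or hydrolysed on work-up are treated as the salt form of the isolated product and are not numbered; carbon-centred organometallic intermediates are numbered.

## Route

Step 1
Reactants: 1 propargyl alcohol (prop-2-yn-1-ol)
Product: 3 (Z)-3-iodo-2-methylprop-2-en-1-ol, via cyclic vinylmagnesium alkoxide 2 (not isolated)
Conditions: MeMgBr (2.5 equiv), CuI (10 mol%), THF/Et2O, −10 °C → rt; then I2, −10 °C → rt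
Reagents that add atoms: methylmagnesium bromide C[Mg]Br; iodine II
Why: Copper-catalysed anti-carbomagnesiation of a propargylic alkoxide puts the methyl group on C2 and magnesium on C3 inside a five-membered chelate with the alkoxide oxygen; iodinolysis with retention should therefore place iodine cis to the CH2OH group.

Step 2
Reactants: 3 (Z)-3-iodo-2-methylprop-2-en-1-ol
Product: 4 [(Z)-3-iodo-2-methylprop-2-enoxy]trimethylsilane
Conditions: TMSCl, Et3N, CH2Cl2, 0 °C
Reagents that add atoms: chlorotrimethylsilane C[Si](C)(C)Cl
Why: Routine O-silylation of a primary alcohol; it places the silicon that is to end on carbon within reach of C3.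

Step 3
Reactants: 4 [(Z)-3-iodo-2-methylprop-2-enoxy]trimethylsilane
Product: 6 (Z)-2-methyl-3-(trimethylsilyl)prop-2-en-1-ol, via (Z)-vinyllithium 5 (not isolated)
Conditions: t-BuLi (2.1 equiv), THF, −78 °C → 0 °C; then H2O
Reagents that add atoms: none
Why: Iodine–lithium exchange with retention is followed by a retro-[1,4]-Brook rearrangement (1,4 O→C silyl shift) through a five-membered siliconate, possible only because lithium and the CH2OSiMe3 group are cis; the silyl group should thus arrive on C3 with the geometry of the iodide, and the alkoxide is protonated on work-up.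

Step 4
Reactants: 7 2,4,6-trihydroxybenzaldehyde
Product: 8 2,4-bis(tert-butyldimethylsilyloxy)-6-hydroxybenzaldehyde
Conditions: TBSCl (2.05 equiv), imidazole, CH2Cl2/DMF, 0 °C
Reagents that add atoms: tert-butyldimethylsilyl chloride CC(C)(C)[Si](C)(C)Cl
Why: Selective phenol silylation: the aldehyde holds one ortho hydroxyl in a hydrogen bond at a time, so the para and one ortho hydroxyl react and the chelated one should remain, as in the usual twofold protection of 2,4,6-trihydroxyaryl carbonyl compounds.

Step 5
Reactants: 8 2,4-bis(tert-butyldimethylsilyloxy)-6-hydroxybenzaldehyde; 6 (Z)-2-methyl-3-(trimethylsilyl)prop-2-en-1-ol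
Product: 9 2,4-bis(tert-butyldimethylsilyloxy)-6-{[(Z)-2-methyl-3-(trimethylsilyl)prop-2-enyl]oxy}benzaldehyde
Conditions: PPh3, DIAD, THF, 0 °C → rt
Reagents that add atoms: none
Why: Mitsunobu etherification of an acidic chelated phenol with a primary allylic alcohol; SN2 at the unhindered CH2 is expected over SN2' at the silicon-bearing carbon, and the near-neutral conditions leave the aryl silyl ethers and the vinylsilane untouched.

Step 6
Reactants: 9 2,4-bis(tert-butyldimethylsilyloxy)-6-{[(Z)-2-methyl-3-(trimethylsilyl)prop-2-enyl]oxy}benzaldehyde
Product: 10 [2,4-bis(tert-butyldimethylsilyloxy)-6-{[(Z)-2-methyl-3-(trimethylsilyl)prop-2-enyl]oxy}phenyl]methanol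
Conditions: NaBH4, THF/MeOH (4:1), −20 °C; pH 7 buffer
Reagents that add atoms: none
Why: Borohydride reduction of an aryl aldehyde; low temperature and a protic medium keep the benzylic alkoxide protonated so that the ortho silyl group should not shift to it, and the acid-labile alcohol is carried on without chromatography on acidic silica.

Step 7
Reactants: 10 [2,4-bis(tert-butyldimethylsilyloxy)-6-{[(Z)-2-methyl-3-(trimethylsilyl)prop-2-enyl]oxy}phenyl]methanol
Product: 11 6,8-bis(tert-butyldimethylsilyloxy)-3-methyl-2,5-dihydro-1-benzoxepine
Conditions: Sc(OTf)3 (10 mol%), 2,6-di-tert-butylpyridine (20 mol%), 4 Å MS, CH2Cl2/MeNO2 (4:1), 1 mM (slow addition of 10), −20 °C → rt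
Reagents that add atoms: none
Why: Sc(OTf)3 should ionise the benzylic alcohol to a cation stabilised by the oxygens on C6, C8 and C9a; the tethered alkene attacks it through the silicon-bearing carbon C4, which forms the C4–C5 bond and a tertiary β-silyl cation at C3, and loss of the trimethylsilyl group to the departed hydroxide (as Me3SiOH) leaves the double bond at C3=C4 and nowhere else. The closest known reaction type is the vinylsilane-terminated cationic cyclisation in its endocyclic mode, which closes oxepenes from oxocarbenium ions, taken together with the Lewis-acid-catalysed substitution of electron-rich benzylic alcohols by π-nucleophiles; here a benzylic cation serves as the initiator. Ring C closes in the 7-endo-trig mode with respect to the vinylsilane, and the ring holds the new double bond cis. No stereocentre is formed. Regioselectivity at the alkene is doubly secured: attack at C4 gives a cation that is both tertiary and β to silicon, whereas the 6-exo alternative through C3 would put the charge on a secondary carbon α to silicon. The Z geometry places silicon cis to the tether, so the C–Si bond can align with the emerging empty orbital inside the cyclic transition state. Chemoselectivity against capture of the cation by a second arene (diarylmethanes) rests on high dilution and on the bulky silyl ethers flanking C7 and C9, and the use of silyl rather than acetal ethers removes the oxygen nucleophile that would otherwise close a 1,3-benzodioxine.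

Step 8
Reactants: 11 6,8-bis(tert-butyldimethylsilyloxy)-3-methyl-2,5-dihydro-1-benzoxepine
Product: 12 3-methyl-2,5-dihydro-1-benzoxepine-6,8-diol
Conditions: Bu4NF (2.2 equiv), AcOH (2.2 equiv), THF, 0 °C
Reagents that add atoms: none
Why: Fluoride cleavage of aryl silyl ethers; buffering with acetic acid avoids a free electron-rich diphenoxide, which would be prone to air oxidation.

Step 9
Reactants: 12 3-methyl-2,5-dihydro-1-benzoxepine-6,8-diol
Product: 13 6,8-bis(methoxymethoxy)-3-methyl-2,5-dihydro-1-benzoxepine
Conditions: NaH, MOMCl, DMF, 0 °C
Reagents that add atoms: chloromethyl methyl ether COCCl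
Why: O-alkylation of phenoxides with a hard electrophile (Williamson type); the acetal ethers are installed only now because they direct the metalation of step 12 and would have interfered with the cation of step 7.

Step 10
Reactants: 14 3-(3,4-dihydroxyphenyl)propanoic acid
Product: 15 3-(3,4-dihydroxyphenyl)-N-methoxy-N-methylpropanamide
Conditions: MeNHOMe·HCl, EDC·HCl, HOBt, N-methylmorpholine, DMF, 0 °C → rt
Reagents that add atoms: N,O-dimethylhydroxylamine hydrochloride CNOC.Cl
Why: Carbodiimide amide coupling; the amine outcompetes the catechol hydroxyls for the active ester, and any aryl ester formed is itself aminolysed.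

Step 11
Reactants: 15 3-(3,4-dihydroxyphenyl)-N-methoxy-N-methylpropanamide
Product: 16 3-[3,4-bis(methoxymethoxy)phenyl]-N-methoxy-N-methylpropanamide
Conditions: MOMCl, i-Pr2NEt, CH2Cl2, 0 °C → 40 °C
Reagents that add atoms: chloromethyl methyl ether COCCl
Why: Acetal protection of the catechol under amine base, which avoids strong bases that could attack the N-methoxy amide; the same group as on ring A allows a single final deprotection.

Step 12
Reactants: 13 6,8-bis(methoxymethoxy)-3-methyl-2,5-dihydro-1-benzoxepine; 16 3-[3,4-bis(methoxymethoxy)phenyl]-N-methoxy-N-methylpropanamide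
Product: 18 3-[3,4-bis(methoxymethoxy)phenyl]-1-[6,8-bis(methoxymethoxy)-3-methyl-2,5-dihydro-1-benzoxepin-7-yl]propan-1-one, via aryllithium 17 (not isolated)
Conditions: n-BuLi (1.05 equiv), THF, −20 °C → 0 °C; then 16, −78 °C → 0 °C; aq NH4Cl
Reagents that add atoms: none
Why: Directed ortho-metalation: C7 is the only position flanked by two methoxymethoxy groups, which bind the base and acidify that hydrogen more than the one at C9 (one acetal, one alkyl ether); the aryllithium then acylates the Weinreb amide, whose chelated tetrahedral adduct prevents a second addition.

Step 13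
Reactants: 18 3-[3,4-bis(methoxymethoxy)phenyl]-1-[6,8-bis(methoxymethoxy)-3-methyl-2,5-dihydro-1-benzoxepin-7-yl]propan-1-one
Product: 19 1-(6,8-dihydroxy-3-methyl-2,5-dihydro-1-benzoxepin-7-yl)-3-(3,4-dihydroxyphenyl)propan-1-one
Conditions: HCl (2 M in MeOH), 40 °C, argon
Reagents that add atoms: none
Why: Acid-catalysed transacetalisation of the four methoxymethyl ethers to methanol; the two next to the ketone are assisted by hydrogen bonding, and the chroman-type capture of a C3 cation by the C6 hydroxyl, which troubles ortho-prenyl phenols, is geometrically impossible here because C3 is already tied to O1 on the far side of C5a.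

## Compound list

1 | propargyl alcohol (prop-2-yn-1-ol) | C#CCO | starting material
2 | 4-methyl-2,5-dihydro-1,2-oxamagnesole (cyclic vinylmagnesium alkoxide) | CC1=C[Mg]OC1 | intermediate (not isolated)
3 | (Z)-3-iodo-2-methylprop-2-en-1-ol | OC/C(C)=C\I | intermediate
4 | [(Z)-3-iodo-2-methylprop-2-enoxy]trimethylsilane | C[Si](C)(C)OC/C(C)=C\I | intermediate
5 | [(Z)-2-methyl-3-(trimethylsilyloxy)prop-1-enyl]lithium | C[Si](C)(C)OC/C(C)=C\[Li] | intermediate (not isolated)
6 | (Z)-2-methyl-3-(trimethylsilyl)prop-2-en-1-ol | OC/C(C)=C\[Si](C)(C)C | intermediate
7 | 2,4,6-trihydroxybenzaldehyde | O=Cc1c(O)cc(O)cc1O | starting material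
8 | 2,4-bis(tert-butyldimethylsilyloxy)-6-hydroxybenzaldehyde | O=Cc1c(O)cc(O[Si](C)(C)C(C)(C)C)cc1O[Si](C)(C)C(C)(C)C | intermediate
9 | 2,4-bis(tert-butyldimethylsilyloxy)-6-{[(Z)-2-methyl-3-(trimethylsilyl)prop-2-enyl]oxy}benzaldehyde | O=Cc1c(O[Si](C)(C)C(C)(C)C)cc(O[Si](C)(C)C(C)(C)C)cc1OC/C(C)=C\[Si](C)(C)C | intermediate
10 | [2,4-bis(tert-butyldimethylsilyloxy)-6-{[(Z)-2-methyl-3-(trimethylsilyl)prop-2-enyl]oxy}phenyl]methanol | OCc1c(O[Si](C)(C)C(C)(C)C)cc(O[Si](C)(C)C(C)(C)C)cc1OC/C(C)=C\[Si](C)(C)C | intermediate
11 | 6,8-bis(tert-butyldimethylsilyloxy)-3-methyl-2,5-dihydro-1-benzoxepine | CC1=CCc2c(cc(O[Si](C)(C)C(C)(C)C)cc2O[Si](C)(C)C(C)(C)C)OC1 | intermediate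
12 | 3-methyl-2,5-dihydro-1-benzoxepine-6,8-diol | CC1=CCc2c(cc(O)cc2O)OC1 | intermediate
13 | 6,8-bis(methoxymethoxy)-3-methyl-2,5-dihydro-1-benzoxepine | CC1=CCc2c(cc(OCOC)cc2OCOC)OC1 | intermediate
14 | 3-(3,4-dihydroxyphenyl)propanoic acid | OC(=O)CCc1ccc(O)c(O)c1 | starting material
15 | 3-(3,4-dihydroxyphenyl)-N-methoxy-N-methylpropanamide | CON(C)C(=O)CCc1ccc(O)c(O)c1 | intermediate
16 | 3-[3,4-bis(methoxymethoxy)phenyl]-N-methoxy-N-methylpropanamide | CON(C)C(=O)CCc1ccc(OCOC)c(OCOC)c1 | intermediate
17 | [6,8-bis(methoxymethoxy)-3-methyl-2,5-dihydro-1-benzoxepin-7-yl]lithium | CC1=CCc2c(cc(OCOC)c([Li])c2OCOC)OC1 | intermediate (not isolated)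
18 | 3-[3,4-bis(methoxymethoxy)phenyl]-1-[6,8-bis(methoxymethoxy)-3-methyl-2,5-dihydro-1-benzoxepin-7-yl]propan-1-one | CC1=CCc2c(cc(OCOC)c(C(=O)CCc3ccc(OCOC)c(OCOC)c3)c2OCOC)OC1 | intermediate
19 | 1-(6,8-dihydroxy-3-methyl-2,5-dihydro-1-benzoxepin-7-yl)-3-(3,4-dihydroxyphenyl)propan-1-one | CC1=CCc2c(cc(O)c(C(=O)CCc3ccc(O)c(O)c3)c2O)OC1 | target

## Step count and least certain steps

Total: 13 steps. Longest linear sequence: 10 steps (1, 2, 3, 5, 6, 7, 8, 9, 12, 13, from propargyl alcohol); the branch from 7 enters at step 5 and the amide branch (steps 10 and 11) at step 12.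

Step 7 (key step). The most likely failure is capture of the benzylic cation by ring A of a second molecule, substrate or product, in a Friedel–Crafts alkylation that leads on to diarylmethane oligomers. A trioxygenated arene is intrinsically a better π-nucleophile than a vinylsilane deactivated by the neighbouring aryloxy group, and a seven-membered closure has only a modest effective molarity. Two further losses are possible: a silyl group may leave the silyloxy-stabilised cation to give a neutral ortho-quinone methide that dimerises, and traces of acid may protodesilylate the vinylsilane before it cyclises. The fallback gives up cation chemistry and closes ring C by olefin metathesis at C3=C4. It sets out from 8 and returns at 11: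
- Mitsunobu etherification of 8 with 2-methylprop-2-en-1-ol should give 2,4-bis(tert-butyldimethylsilyloxy)-6-[(2-methylprop-2-enyl)oxy]benzaldehyde F1.
- Wittig reaction with Ph3P=CHOMe gives the enol ether 1,5-bis(tert-butyldimethylsilyloxy)-2-(2-methoxyethenyl)-3-[(2-methylprop-2-enyl)oxy]benzene F2.
- Mild aqueous acid hydrolysis gives {2,4-bis(tert-butyldimethylsilyloxy)-6-[(2-methylprop-2-enyl)oxy]phenyl}acetaldehyde F3.
- Methylenation with Ph3P=CH2 gives the diene 1,5-bis(tert-butyldimethylsilyloxy)-3-[(2-methylprop-2-enyl)oxy]-2-(prop-2-enyl)benzene F4.
- Second-generation Grubbs catalyst in CH2Cl2 closes the ring to 11.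

This costs five steps in place of three, but the alkene position is fixed by the position of the two olefins.

Step 12. Three things can go wrong. Metalation may stray from C7 to the C5 methylene (benzylic, allylic and next to an acetal oxygen), to C2 (which would open ring C by elimination of the aryloxide), or to C9. The hindered 2,6-dialkoxyaryllithium may also act as a base towards the amide, removing an α-proton or triggering loss of formaldehyde from the N-methoxy group, instead of adding. The fallback replaces the acylation by carbonyl addition followed by oxidation, sets out from 16 and 13, and returns at 18. Reduction of 16 with i-Bu2AlH at −78 °C should give 3-[3,4-bis(methoxymethoxy)phenyl]propanal F5. Addition of 17 (from 13 as in step 12) to this far more electrophilic and less hindered carbonyl gives 3-[3,4-bis(methoxymethoxy)phenyl]-1-[6,8-bis(methoxymethoxy)-3-methyl-2,5-dihydro-1-benzoxepin-7-yl]propan-1-ol F6 (racemic). Dess–Martin periodinane oxidation gives 18.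

Step 6. The sodium alkoxide formed on hydride addition lies next to an aryl silyl ether, and a 1,4 O→O silyl shift to the benzylic oxygen is possible because a phenoxide is the better leaving group. In addition, 10 ionises so easily that it may decompose during isolation. The fallback changes the silyl group to one that does not migrate and that shields ring A more strongly in the cyclisation. It sets out from 7 and returns at 12:
- TIPSCl and imidazole in DMF should give 2-hydroxy-4,6-bis(triisopropylsilyloxy)benzaldehyde F7.
- Mitsunobu etherification with 6 gives 2-{[(Z)-2-methyl-3-(trimethylsilyl)prop-2-enyl]oxy}-4,6-bis(triisopropylsilyloxy)benzaldehyde F8.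
- NaBH4 reduction gives [2-{[(Z)-2-methyl-3-(trimethylsilyl)prop-2-enyl]oxy}-4,6-bis(triisopropylsilyloxy)phenyl]methanol F9.
- Cyclisation under the conditions of step 7 gives 3-methyl-6,8-bis(triisopropylsilyloxy)-2,5-dihydro-1-benzoxepine F10.
- Bu4NF then gives 12.

Step 13. The catechol acetals are the slowest to cleave. While they are being removed, the acid may protonate the trisubstituted alkene (leading to double-bond migration into conjugation or addition of methanol at C3) or ionise the allylic aryl ether. The fallback takes the catechol out of the acid step by protecting it as silyl ethers. It sets out from 15 and returns at 19: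
- TBSCl and imidazole should convert 15 into 3-[3,4-bis(tert-butyldimethylsilyloxy)phenyl]-N-methoxy-N-methylpropanamide F11.
- Acylation of 17 with F11 as in step 12 gives 3-[3,4-bis(tert-butyldimethylsilyloxy)phenyl]-1-[6,8-bis(methoxymethoxy)-3-methyl-2,5-dihydro-1-benzoxepin-7-yl]propan-1-one F12.
- Bu4NF buffered with AcOH frees the catechol to give 1-[6,8-bis(methoxymethoxy)-3-methyl-2,5-dihydro-1-benzoxepin-7-yl]-3-(3,4-dihydroxyphenyl)propan-1-one F13.
- Only the two acetals beside the ketone remain; these are activated by chelation and should fall to brief treatment with cold dilute HCl in MeOH, giving 19.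

## Further compounds

F1 | step 7 | 2,4-bis(tert-butyldimethylsilyloxy)-6-[(2-methylprop-2-enyl)oxy]benzaldehyde | O=Cc1c(O[Si](C)(C)C(C)(C)C)cc(O[Si](C)(C)C(C)(C)C)cc1OCC(C)=C
F2 | step 7 | 1,5-bis(tert-butyldimethylsilyloxy)-2-(2-methoxyethenyl)-3-[(2-methylprop-2-enyl)oxy]benzene (E/Z mixture) | COC=Cc1c(O[Si](C)(C)C(C)(C)C)cc(O[Si](C)(C)C(C)(C)C)cc1OCC(C)=C
F3 | step 7 | {2,4-bis(tert-butyldimethylsilyloxy)-6-[(2-methylprop-2-enyl)oxy]phenyl}acetaldehyde | O=CCc1c(O[Si](C)(C)C(C)(C)C)cc(O[Si](C)(C)C(C)(C)C)cc1OCC(C)=C
F4 | step 7 | 1,5-bis(tert-butyldimethylsilyloxy)-3-[(2-methylprop-2-enyl)oxy]-2-(prop-2-enyl)benzene | C=CCc1c(O[Si](C)(C)C(C)(C)C)cc(O[Si](C)(C)C(C)(C)C)cc1OCC(C)=C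
F5 | step 12 | 3-[3,4-bis(methoxymethoxy)phenyl]propanal | O=CCCc1ccc(OCOC)c(OCOC)c1
F6 | step 12 | 3-[3,4-bis(methoxymethoxy)phenyl]-1-[6,8-bis(methoxymethoxy)-3-methyl-2,5-dihydro-1-benzoxepin-7-yl]propan-1-ol (racemic) | CC1=CCc2c(cc(OCOC)c(C(O)CCc3ccc(OCOC)c(OCOC)c3)c2OCOC)OC1
F7 | step 6 | 2-hydroxy-4,6-bis(triisopropylsilyloxy)benzaldehyde | O=Cc1c(O)cc(O[Si](C(C)C)(C(C)C)C(C)C)cc1O[Si](C(C)C)(C(C)C)C(C)C
F8 | step 6 | 2-{[(Z)-2-methyl-3-(trimethylsilyl)prop-2-enyl]oxy}-4,6-bis(triisopropylsilyloxy)benzaldehyde | O=Cc1c(O[Si](C(C)C)(C(C)C)C(C)C)cc(O[Si](C(C)C)(C(C)C)C(C)C)cc1OC/C(C)=C\[Si](C)(C)C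
F9 | step 6 | [2-{[(Z)-2-methyl-3-(trimethylsilyl)prop-2-enyl]oxy}-4,6-bis(triisopropylsilyloxy)phenyl]methanol | OCc1c(O[Si](C(C)C)(C(C)C)C(C)C)cc(O[Si](C(C)C)(C(C)C)C(C)C)cc1OC/C(C)=C\[Si](C)(C)C
F10 | step 6 | 3-methyl-6,8-bis(triisopropylsilyloxy)-2,5-dihydro-1-benzoxepine | CC1=CCc2c(cc(O[Si](C(C)C)(C(C)C)C(C)C)cc2O[Si](C(C)C)(C(C)C)C(C)C)OC1
F11 | step 13 | 3-[3,4-bis(tert-butyldimethylsilyloxy)phenyl]-N-methoxy-N-methylpropanamide | CON(C)C(=O)CCc1ccc(O[Si](C)(C)C(C)(C)C)c(O[Si](C)(C)C(C)(C)C)c1
F12 | step 13 | 3-[3,4-bis(tert-butyldimethylsilyloxy)phenyl]-1-[6,8-bis(methoxymethoxy)-3-methyl-2,5-dihydro-1-benzoxepin-7-yl]propan-1-one | CC1=CCc2c(cc(OCOC)c(C(=O)CCc3ccc(O[Si](C)(C)C(C)(C)C)c(O[Si](C)(C)C(C)(C)C)c3)c2OCOC)OC1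
F13 | step 13 | 1-[6,8-bis(methoxymethoxy)-3-methyl-2,5-dihydro-1-benzoxepin-7-yl]-3-(3,4-dihydroxyphenyl)propan-1-one | CC1=CCc2c(cc(OCOC)c(C(=O)CCc3ccc(O)c(O)c3)c2OCOC)OC1
A1 | alternative 1 | 6-{4-[3,4-bis(methoxymethoxy)phenyl]-2-oxobutyl}-4-hydroxy-2H-pyran-2-one | O=C1C=C(O)C=C(CC(=O)CCc2ccc(OCOC)c(OCOC)c2)O1
A2 | alternative 1 | 3-[3,4-bis(methoxymethoxy)phenyl]-1-(2,4,6-trihydroxyphenyl)propan-1-one | COCOc1ccc(CCC(=O)c2c(O)cc(O)cc2O)cc1OCOC
A3 | alternative 2 | 3-[3,4-bis(methoxymethoxy)phenyl]-1-{2,6-dihydroxy-4-[(phenylsulfanyl)methoxy]-3-[(Z)-3-(trimethylsilyl)but-2-enyl]phenyl}propan-1-one | C[Si](C)(C)/C(C)=C\Cc1c(O)c(C(=O)CCc2ccc(OCOC)c(OCOC)c2)c(O)cc1OCSc1ccccc1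
A4 | alternative 2 | 3-[3,4-bis(methoxymethoxy)phenyl]-1-(6,8-dihydroxy-3-methyl-2,5-dihydro-1-benzoxepin-7-yl)propan-1-one | CC1=CCc2c(cc(O)c(C(=O)CCc3ccc(OCOC)c(OCOC)c3)c2O)OC1
A5 | alternative 3 | 6-(tert-butyldimethylsilyloxy)-1-(prop-1-en-2-yl)spiro[2.5]octane-4,8-dione (racemic, mixture of diastereomers) | CC(=C)C1CC12C(=O)CC(O[Si](C)(C)C(C)(C)C)CC2=O
A6 | alternative 3 | 8-(tert-butyldimethylsilyloxy)-3-methyl-2,5,8,9-tetrahydro-1-benzoxepin-6(7H)-one (racemic, one enantiomer drawn) | CC1=CCC2=C(OC1)C[C@H](O[Si](C)(C)C(C)(C)C)CC2=O
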